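**Strategy.** Ring numbering: O1, C2 (3,4-dimethoxyphenyl carbon), C3, C4, C5 (syringyl carbon). The ring is closed at C2–C3 by a low-valent titanium keto-ester (McMurry) coupling. The step exploits that C2 is an aryl- and O1-bearing carbon and C3 a methyl-bearing carbon: in the precursor C2 is the acyl carbon of a 3,4-dimethoxybenzoate on O1 and C3 a methyl ketone, held 1,4 by O1–C5–C4. One operation gives the C2=C3 enol ether of a 2,3-dihydrofuran. Syn hydrogenation, anti to the cis C4-methyl/C5-aryl pair, then fixes the cis-3,4-dimethyl unit, and acid equilibration turns both aryl groups trans to their neighbouring methyls.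

Key step: step 4

Remark on the target: it is read as (2S,3S,4R,5R) in the numbering above, i.e. 2,3-trans, 3,4-cis, 4,5-trans, with both aryl groups on the face opposite the two methyl groups.

Remark on step 1: the sense of induction is assumed by analogy with allylboration under the same catalyst class (Si-face addition with the S catalyst). If it ran the other way, the R catalyst would be used.

**Step 1**
Reactants: 1 4-(benzyloxy)-3,5-dimethoxybenzaldehyde; 2 (Z)-crotylboronic acid pinacol ester
Product: 3 (1S,2R)-1-[4-(benzyloxy)-3,5-dimethoxyphenyl]-2-methylbut-3-en-1-ol (syn)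
Conditions: (S)-3,3'-bis(2,4,6-triisopropylphenyl)-1,1'-binaphthyl-2,2'-diyl hydrogen phosphate (5 mol %), 4 Å MS, toluene, −30 to 0 °C; aqueous work-up
Reagents that add atoms: (Z)-crotylboronic acid pinacol ester 2, C/C=C\CB1OC(C)(C)C(C)(C)O1
Why: Chiral phosphoric acid-catalysed asymmetric crotylboration through a closed chair (Zimmerman–Traxler) transition state, in which the Z geometry of the boronate should give the syn relationship and the catalyst should choose the Si face of the aldehyde, setting the future C5 (1S) and C4 (2R).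

**Step 2**
Reactants: 3 the syn homoallylic alcohol; 4 3,4-dimethoxybenzoyl chloride
Product: 5 (1S,2R)-1-[4-(benzyloxy)-3,5-dimethoxyphenyl]-2-methylbut-3-en-1-yl 3,4-dimethoxybenzoate
Conditions: Et3N, DMAP (cat.), CH2Cl2, 0 °C to rt
Reagents that add atoms: 3,4-dimethoxybenzoyl chloride 4, COc1ccc(C(=O)Cl)cc1OC
Why: DMAP-catalysed acylation (nucleophilic acyl substitution) of the secondary alcohol, which installs O1–C2 at the ester oxidation level without touching a stereocentre.

**Step 3**
Reactants: 5 the homoallylic 3,4-dimethoxybenzoate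
Product: 6 (1S,2S)-1-[4-(benzyloxy)-3,5-dimethoxyphenyl]-2-methyl-3-oxobutyl 3,4-dimethoxybenzoate
Conditions: PdCl2 (10 mol %), CuCl (cat.), O2 (1 atm), DMF/H2O 7:1, rt
Reagents that add atoms: water, O
Why: Tsuji–Wacker oxidation, in which Markovnikov hydroxypalladation of the terminal alkene should give the methyl ketone (future C3 and its methyl); the neighbouring stereocentre is not involved, and the descriptor changes only through CIP priorities.

**Step 4**
Reactants: 6 the keto ester
Product: 7 (2S,3R)-2-[4-(benzyloxy)-3,5-dimethoxyphenyl]-5-(3,4-dimethoxyphenyl)-3,4-dimethyl-2,3-dihydrofuran (aryl and methyl on the two sp3 carbons cis)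
Conditions: TiCl3 (6 equiv), Zn–Cu couple, pyridine (additive), DME, reflux; 6 added by syringe pump over 12 h (about 0.005 M)
Reagents that add atoms: none
Why: Low-valent titanium should reduce the methyl ketone to a titanium-bound ketyl at C3, which adds to the ester carbonyl C2; the titanium-bound 1,2-dioxygenated intermediate is then deoxygenated to the C2=C3 enol ether. The closest known reaction type is the McMurry keto-ester (oxo-ester) coupling that gives cyclic enol ethers, furans and benzofurans. The ring O1–C2–C3–C4–C5 closes by 5-exo-trig attack of the C3 ketyl on the ester C=O, whose oxygen stays exocyclic until it is removed. No stereocentre is formed; C4 and C5 are carried through, and the new tetrasubstituted alkene is the handle by which step 5 sets C2 and C3. The step needs ketone–ester coupling to win over intermolecular ketone–ketone coupling, which the five-membered tether, slow addition and high dilution should secure, and the ketone, being the more easily reduced carbonyl, should be the only site of ketyl formation. The non-basic, buffered medium is meant to protect the enolisable C4 centre and the benzylic C5–O bond.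

**Step 5**
Reactants: 7 the 2,3-dihydrofuran
Product: 9 4-[(2S,3R,4S,5R)-5-(3,4-dimethoxyphenyl)-3,4-dimethyloxolan-2-yl]-2,6-dimethoxyphenol (all-cis), via phenolic dihydrofuran 8 (not isolated)
Conditions: H2 (3 bar), 10% Pd/C, EtOAc, rt
Reagents that add atoms: none
Why: Heterogeneous catalytic hydrogenation with concurrent hydrogenolysis of the aryl benzyl ether, in which H2 should add syn to C2=C3 from the face opposite the cis C4 methyl and C5 aryl, setting C3 (methyl cis to the C4 methyl) and C2 (aryl cis to the C3 methyl).

**Step 6**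
Reactants: 9 the all-cis tetrahydrofuran
Product: 11 4-[(2R,3R,4S,5S)-5-(3,4-dimethoxyphenyl)-3,4-dimethyloxolan-2-yl]-2,6-dimethoxyphenol (target), via C5-epimerised tetrahydrofuran 10 (not isolated)
Conditions: BF3·OEt2 (0.5 equiv), CH2Cl2, −20 °C to rt
Reagents that add atoms: none
Why: Lewis acid-promoted thermodynamic epimerisation of the two benzylic ether centres, in which reversible ionisation of C5–O1 and C2–O1 to para-oxygen-stabilised benzylic cations and re-closure should move each aryl group trans to its neighbouring methyl while C3 and C4 are not touched.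

**Compound list**
1 | 4-(benzyloxy)-3,5-dimethoxybenzaldehyde | COc1cc(C=O)cc(OC)c1OCc1ccccc1 | starting material
2 | (Z)-crotylboronic acid pinacol ester, 2-[(2Z)-but-2-en-1-yl]-4,4,5,5-tetramethyl-1,3,2-dioxaborolane | C/C=C\CB1OC(C)(C)C(C)(C)O1 | starting material
3 | (1S,2R)-1-[4-(benzyloxy)-3,5-dimethoxyphenyl]-2-methylbut-3-en-1-ol | C=C[C@@H](C)[C@H](O)c1cc(OC)c(OCc2ccccc2)c(OC)c1 | intermediate
4 | 3,4-dimethoxybenzoyl chloride | COc1ccc(C(=O)Cl)cc1OC | starting material
5 | (1S,2R)-1-[4-(benzyloxy)-3,5-dimethoxyphenyl]-2-methylbut-3-en-1-yl 3,4-dimethoxybenzoate | C=C[C@@H](C)[C@H](OC(=O)c1ccc(OC)c(OC)c1)c1cc(OC)c(OCc2ccccc2)c(OC)c1 | intermediate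
6 | (1S,2S)-1-[4-(benzyloxy)-3,5-dimethoxyphenyl]-2-methyl-3-oxobutyl 3,4-dimethoxybenzoate | CC(=O)[C@@H](C)[C@H](OC(=O)c1ccc(OC)c(OC)c1)c1cc(OC)c(OCc2ccccc2)c(OC)c1 | intermediate
7 | (2S,3R)-2-[4-(benzyloxy)-3,5-dimethoxyphenyl]-5-(3,4-dimethoxyphenyl)-3,4-dimethyl-2,3-dihydrofuran | COc1ccc(C2=C(C)[C@@H](C)[C@@H](c3cc(OC)c(OCc4ccccc4)c(OC)c3)O2)cc1OC | intermediate
8 | 4-[(2S,3R)-5-(3,4-dimethoxyphenyl)-3,4-dimethyl-2,3-dihydrofuran-2-yl]-2,6-dimethoxyphenol | COc1ccc(C2=C(C)[C@@H](C)[C@@H](c3cc(OC)c(O)c(OC)c3)O2)cc1OC | intermediate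
9 | 4-[(2S,3R,4S,5R)-5-(3,4-dimethoxyphenyl)-3,4-dimethyloxolan-2-yl]-2,6-dimethoxyphenol (all-cis) | COc1ccc([C@@H]2O[C@H](c3cc(OC)c(O)c(OC)c3)[C@H](C)[C@@H]2C)cc1OC | intermediate
10 | 4-[(2R,3R,4S,5R)-5-(3,4-dimethoxyphenyl)-3,4-dimethyloxolan-2-yl]-2,6-dimethoxyphenol (syringyl ring trans to its neighbouring methyl, dimethoxyphenyl ring still cis) | COc1ccc([C@@H]2O[C@@H](c3cc(OC)c(O)c(OC)c3)[C@H](C)[C@@H]2C)cc1OC | intermediate
11 | 4-[(2R,3R,4S,5S)-5-(3,4-dimethoxyphenyl)-3,4-dimethyloxolan-2-yl]-2,6-dimethoxyphenol | COc1ccc([C@H]2O[C@@H](c3cc(OC)c(O)c(OC)c3)[C@H](C)[C@@H]2C)cc1OC | target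

**Total step count:** 6. **Longest linear sequence:** 6 steps (from 1).

**Steps most likely to fail**

Step 4. The Lewis-acidic low-valent titanium may ionise or reductively cleave the benzylic C5–O ester bond, the ketone may enolise and scramble C4, or intermolecular ketone coupling may outrun ring closure. The fallback closes the same C2=C3 bond by olefin metathesis instead of reductive carbonyl coupling. It sets out from 6: both carbonyl groups are methylenated with dimethyltitanocene, Cp2TiMe2 (toluene, 65 °C), to the bis-methylenated diene F1. Ring-closing metathesis with Mo(CHCMe2Ph)(N-2,6-iPr2C6H3)[OC(CF3)2Me]2 (benzene, 60 °C) then joins the two 1,1-disubstituted alkenes with loss of ethylene, and the route is rejoined at 7.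

Step 5. Palladium may over-reduce by cleaving the ring benzylic C–O bonds, may dehydrogenate the dihydrofuran to the furan, or may reduce the hindered tetrasubstituted enol ether too slowly. The fallback sets out from 7 and changes both the catalyst type and the order of the endgame. Homogeneous hydrogenation with [Ir(cod)(PCy3)(py)]PF6 (H2, CH2Cl2, rt) does not hydrogenolyse C–O bonds and should give the O-benzyl all-cis tetrahydrofuran F2 by the same facial approach. BF3·OEt2 equilibration is then run on the benzyl ether, through the O-benzyl C5-epimer F3 (not isolated) to the O-benzyl ether of the target F4. A short hydrogenolysis (H2, Pd/C, EtOAc) comes last and rejoins the route at 11.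

Step 6. The ring-opened benzylic cation may lose a proton (E1), which would erase the C3/C4 configuration, or may be captured by the other aryl ring (aryltetralin formation) or by another molecule. The fallback sets out from 9 and replaces cationic by radical equilibration. A catalytic thiyl radical (triisopropylsilanethiol with an organic photocatalyst under blue light, or PhSSPh under 365 nm light) should abstract and return hydrogen reversibly at the two weak benzylic ether C–H bonds (C2–H and C5–H). This drives the same thermodynamic inversion through 10 to 11 without carbocations and makes no new compound (F0).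

**Further compounds**
F1 | step 4 | (1S,2R)-1-[4-(benzyloxy)-3,5-dimethoxyphenyl]-2,3-dimethylbut-3-en-1-yl 1-(3,4-dimethoxyphenyl)ethenyl ether (bis-methylenated diene) | C=C(C)[C@@H](C)[C@H](OC(=C)c1ccc(OC)c(OC)c1)c1cc(OC)c(OCc2ccccc2)c(OC)c1
F2 | step 5 | (2R,3S,4R,5S)-5-[4-(benzyloxy)-3,5-dimethoxyphenyl]-2-(3,4-dimethoxyphenyl)-3,4-dimethyltetrahydrofuran (O-benzyl all-cis) | COc1ccc([C@@H]2O[C@H](c3cc(OC)c(OCc4ccccc4)c(OC)c3)[C@H](C)[C@@H]2C)cc1OC
F3 | step 5 | (2R,3S,4R,5R)-5-[4-(benzyloxy)-3,5-dimethoxyphenyl]-2-(3,4-dimethoxyphenyl)-3,4-dimethyltetrahydrofuran (O-benzyl C5-epimer) | COc1ccc([C@@H]2O[C@@H](c3cc(OC)c(OCc4ccccc4)c(OC)c3)[C@H](C)[C@@H]2C)cc1OC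
F4 | step 5 | (2S,3S,4R,5R)-5-[4-(benzyloxy)-3,5-dimethoxyphenyl]-2-(3,4-dimethoxyphenyl)-3,4-dimethyltetrahydrofuran (O-benzyl ether of the target) | COc1ccc([C@H]2O[C@@H](c3cc(OC)c(OCc4ccccc4)c(OC)c3)[C@H](C)[C@@H]2C)cc1OC
F0 | step 6 | none | none
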